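## Retrosynthetic overview

1. The target comes from propionylation of a C2 alcohol that is set, together with the C14 acetate, by an Evans–Tishchenko reduction of a ten-membered β-hydroxy ketone.
2. Ring B (ten-membered) is made by a palladium-catalysed decarboxylative ring contraction of a 12-membered allyl β-keto lactone; this key step forms the C3–C4 bond and extrudes CO2.
3. The 12-membered lactone and the butenolide come from one intramolecular Nozaki–Hiyama–Kishi addition/lactonisation (C6–C7 and C7–O) across an ester tether.
4. Ring A comes from a Michael/aldol annulation of 3-methylpentane-2,4-dione with a (2Z,5E)-dienal ester that already carries C7–C9 and C17–C19, followed by deconjugation and ketone reduction.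
5. Order of ring formation: ring A, then butenolide plus 12-membered lactone, then ring B by contraction.

Assumption: the numbered starting materials are taken as commercial. Ring positions are named with the briarane numbering of the target: C1 quaternary, C2–C9 in ring B, C10–C14 in ring A, C15/C16/C18/C20 the methyls on C1/C5/C17/C11, C19 the lactone carbonyl.

## Route

Step 1
Reactants: 1 3,3-dimethoxyprop-1-yne; 2 methyl chloroformate
Product: 3 methyl 4,4-dimethoxybut-2-ynoate
Conditions: n-BuLi, THF, −78 °C; then 2, −78 to 0 °C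
Reagents that add atoms: none
Why: Acylation of the lithium acetylide with a chloroformate gives the ynoate that will become C7, C8, C17 and C19.

Step 2
Reactants: 3 methyl 4,4-dimethoxybut-2-ynoate; 4 allylmagnesium bromide; 5 iodomethane
Product: 6 methyl (2Z)-3-(dimethoxymethyl)-2-methylhexa-2,5-dienoate
Conditions: 4, CuBr·SMe2 (1.1 equiv), THF, −78 °C; 3; then 5, HMPA, −78 to −30 °C
Reagents that add atoms: none
Why: Syn carbocupration of the ynoate followed by C-methylation of the α-cuprio ester on the side of the smaller β-substituent places the ester cis to the acetal carbon, which is the geometry the butenolide needs (tandem conjugate addition/alkylation).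

Step 3
Reactants: 6 methyl (2Z)-3-(dimethoxymethyl)-2-methylhexa-2,5-dienoate; 7 2-methylprop-2-enal
Product: 8 methyl (2Z,5E)-3-(dimethoxymethyl)-2,6-dimethyl-7-oxohepta-2,5-dienoate
Conditions: 7 (5 equiv), second-generation Grubbs catalyst (5 mol %), CH2Cl2, 40 °C
Reagents that add atoms: none
Why: Olefin cross-metathesis of the terminal alkene with methacrolein gives the (E)-2-methyl enal (C10–C12 with C20), and the tetrasubstituted enoate is inert.

Step 4
Reactants: 9 prop-2-yn-1-ol; 10 methylmagnesium bromide
Product: 11 (2Z)-3-iodo-2-methylprop-2-en-1-ol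
Conditions: 10 (2.2 equiv), CuI (10 mol %), THF, −20 to 23 °C; then I2, −78 °C
Reagents that add atoms: iodine (II)
Why: Copper-catalysed anti carbomagnesiation of the propargylic alkoxide through the chelated alkenylmagnesium and iodinolysis gives the (Z)-iodide with iodine cis to CH2OH, which later becomes the Z C5=C6 olefin.

Step 5
Reactants: 11 (2Z)-3-iodo-2-methylprop-2-en-1-ol
Product: 12 (2Z)-3-iodo-2-methylprop-2-en-1-yl 1H-imidazole-1-carboxylate
Conditions: 1,1'-carbonyldiimidazole, CH2Cl2, 23 °C
Reagents that add atoms: 1,1'-carbonyldiimidazole (O=C(n1ccnc1)n1ccnc1)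
Why: Acyl transfer from carbonyldiimidazole to the alcohol gives an imidazole carbamate that serves as a C-acylating agent.

Step 6
Reactants: 8 methyl (2Z,5E)-3-(dimethoxymethyl)-2,6-dimethyl-7-oxohepta-2,5-dienoate; 13 3-methylpentane-2,4-dione
Product: 15 methyl (2Z)-4-[6-acetyl-2,6-dimethyl-5-oxocyclohex-3-en-1-yl]-3-(dimethoxymethyl)-2-methylbut-2-enoate (C1 and C10 as in the target; C11 epimers), via Michael adduct 14 (not isolated)
Conditions: 9-amino-9-deoxy-epi-quinine (20 mol %), CF3CO2H (40 mol %), toluene, 40 °C; then p-toluenesulfonic acid (20 mol %), 80 °C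
Reagents that add atoms: none
Why: Iminium-ion Michael addition of the diketone to the α-branched enal sets C10 under catalyst control, and the aldol condensation then closes ring A through the chair that keeps the C10 side chain and the spectator acetyl trans-diequatorial, setting C1 with its methyl cis to the side chain (Robinson-type annulation; C11 is erased in step 8).

Step 7
Reactants: 15 methyl (2Z)-4-[6-acetyl-2,6-dimethyl-5-oxocyclohex-3-en-1-yl]-3-(dimethoxymethyl)-2-methylbut-2-enoate; 12 (2Z)-3-iodo-2-methylprop-2-en-1-yl 1H-imidazole-1-carboxylate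
Product: 16 (2Z)-3-iodo-2-methylprop-2-en-1-yl β-keto ester of 15 (the acetyl group has become C(=O)CH2CO2CH2C(CH3)=CHI)
Conditions: LiN(SiMe3)2 (2.1 equiv), THF, −78 °C; then 12, BF3·OEt2, −78 to −40 °C
Reagents that add atoms: none
Why: Kinetic enolisation of the methyl ketone (C1 is quaternary, so there is no other fast site) and C-acylation with the imidazole carbamate give the allyl β-keto ester (Claisen-type acylation).

Step 8
Reactants: 16 allyl β-keto ester (conjugated enone)
Product: 17 β,γ-unsaturated ketone (C11=C12; C14 ketone; otherwise as 16)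
Conditions: KOt-Bu (2.2 equiv), THF/t-BuOH, −40 to 0 °C; then AcOH, −78 °C
Reagents that add atoms: none
Why: With the β-keto ester protected as its enolate, the extended enolate of the ring enone forms by γ-deprotonation at C11 and is protonated kinetically at C13, which moves the olefin to C11=C12 and removes the C11 stereocentre (classical enone deconjugation).

Step 9
Reactants: 17 β,γ-unsaturated ketone
Product: 18 C14 alcohol (14-OH cis to the C2 acyl chain and trans to C15)
Conditions: LiN(SiMe3)2 (1.05 equiv), THF, −78 °C; then LiBH(s-Bu)3, −78 °C; aq. NH4Cl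
Reagents that add atoms: none
Why: With the β-keto ester masked as its enolate, the bulky hydride attacks the ring ketone from the face of the C1 methyl, anti to the larger side chain, which sets C14 (substrate-controlled ketone reduction).

Step 10
Reactants: 18 C14 alcohol with dimethyl acetal
Product: 19 aldehyde: methyl (2Z)-3-formyl-2-methylbut-2-enoate unit on C9 (otherwise as 18)
Conditions: pyridinium p-toluenesulfonate (10 mol %), acetone/H2O 10:1, 23 °C
Reagents that add atoms: water (O)
Why: The acetal on an sp2 carbon hydrolyses through a stabilised oxocarbenium ion under conditions mild enough to spare the δ-hydroxy β-keto ester (acetal hydrolysis).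

Step 11
Reactants: 19 aldehyde with (Z)-alkenyl iodide
Product: 21 12-membered allyl β-keto lactone carrying the butenolide and ring A (C7 as in the target), via seco hydroxy ester 20 (not isolated)
Conditions: CrCl2 (8 equiv), NiCl2 (2 mol %), (S)-N-[2-(4-isopropyl-4,5-dihydrooxazol-2-yl)-6-methylphenyl]methanesulfonamide (8.8 equiv), Et3N, THF, 0.002 M, 23 °C; then pyridinium p-toluenesulfonate
Reagents that add atoms: none
Why: In this Nozaki–Hiyama–Kishi macrocyclisation the alkenylchromium adds to the aldehyde with retention of the Z geometry, the chiral sulfonamide on trivalent chromium selects the aldehyde face to give (7S), and the alkoxide lactonises onto the cis methyl ester to form the butenolide.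

Step 12
Reactants: 21 12-membered allyl β-keto lactone
Product: 22 14-hydroxy-2-oxobriara-5(Z),8(17),11-trien-19,7-olide (stereocentres as in the target)
Conditions: Pd(PPh3)4 (10 mol %), THF, 0.005 M, 40 °C
Reagents that add atoms: none
Why: Proposed new method: zerovalent palladium ionises the primary allylic β-keto ester of the 12-membered lactone, the β-keto carboxylate loses CO2 to give a C3 ketone enolate held in the same ion pair, and C3 attacks the unsubstituted allyl terminus C4 (distal to the oxygen-bearing C7) faster than the anti-configured allyl can isomerise, so the ester bridge is excised and the ring contracts to the ten-membered carbocycle with the Z C5=C6 olefin; the closest known reaction is the Tsuji–Saegusa decarboxylative allylation (Carroll type) of acyclic allyl β-keto esters, which has not been shown as a macrolactone-to-carbocycle ring contraction.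

Step 13
Reactants: 22 14-hydroxy-2-oxobriara-5(Z),8(17),11-trien-19,7-olide; 23 acetaldehyde
Product: 24 14-acetoxy-2-hydroxybriara-5(Z),8(17),11-trien-19,7-olide (stereocentres as in the target)
Conditions: SmI2 (30 mol %), 23 (10 equiv), THF, −10 °C
Reagents that add atoms: none
Why: In this Evans–Tishchenko reduction the samarium-bound hemiacetal formed from the C14 hydroxyl and acetaldehyde delivers hydride intramolecularly to the C2 ketone, giving the 1,3-anti product with (2S) and leaving the acetate on O14.

Step 14
Reactants: 24 14-acetoxy-2-hydroxybriara-5(Z),8(17),11-trien-19,7-olide; 25 propanoyl chloride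
Product: 26 CNP0112230.2, (1S,2S,7S,10S,14S,5Z)-14-acetoxy-2-propanoyloxybriara-5,8(17),11-trien-19,7-olide
Conditions: 25, pyridine, 4-(dimethylamino)pyridine (10 mol %), CH2Cl2, 0 °C
Reagents that add atoms: none
Why: Nucleophile-catalysed acylation of the remaining secondary alcohol gives the target; the short, cold reaction limits acetate migration.

## Compound list

1 | 3,3-dimethoxyprop-1-yne | C#CC(OC)OC | starting material
2 | methyl chloroformate | COC(=O)Cl | starting material
3 | methyl 4,4-dimethoxybut-2-ynoate | COC(=O)C#CC(OC)OC | intermediate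
4 | allylmagnesium bromide | C=CC[Mg]Br | starting material
5 | iodomethane | CI | starting material
6 | methyl (2Z)-3-(dimethoxymethyl)-2-methylhexa-2,5-dienoate | COC(=O)/C(C)=C(\C(OC)OC)CC=C | intermediate
7 | 2-methylprop-2-enal (methacrolein) | CC(=C)C=O | starting material
8 | methyl (2Z,5E)-3-(dimethoxymethyl)-2,6-dimethyl-7-oxohepta-2,5-dienoate | COC(=O)/C(C)=C(\C(OC)OC)C/C=C(\C)C=O | intermediate
9 | prop-2-yn-1-ol | OCC#C | starting material
10 | methylmagnesium bromide | C[Mg]Br | starting material
11 | (2Z)-3-iodo-2-methylprop-2-en-1-ol | OC/C(C)=C\I | intermediate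
12 | (2Z)-3-iodo-2-methylprop-2-en-1-yl 1H-imidazole-1-carboxylate | O=C(OC/C(C)=C\I)n1ccnc1 | intermediate
13 | 3-methylpentane-2,4-dione | CC(=O)C(C)C(C)=O | starting material
14 | Michael adduct, methyl (2Z)-6-acetyl-3-(dimethoxymethyl)-2,6-dimethyl-7-oxo-5-(1-oxopropan-2-yl)oct-2-enoate (C10 as in 15; formyl-bearing carbon a mixture; not isolated) | COC(=O)/C(C)=C(\C(OC)OC)C[C@@H](C(C)C=O)C(C)(C(C)=O)C(C)=O | intermediate
15 | methyl (2Z)-4-[6-acetyl-2,6-dimethyl-5-oxocyclohex-3-en-1-yl]-3-(dimethoxymethyl)-2-methylbut-2-enoate (C15 methyl cis to the C9 side chain; C11 epimers) | COC(=O)/C(C)=C(\C(OC)OC)C[C@H]2C(C)C=CC(=O)[C@]2(C)C(C)=O | intermediate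
16 | (2Z)-3-iodo-2-methylprop-2-en-1-yl β-keto ester of 15 (conjugated C12=C13 enone) | COC(=O)/C(C)=C(\C(OC)OC)C[C@H]2C(C)C=CC(=O)[C@]2(C)C(=O)CC(=O)OC/C(C)=C\I | intermediate
17 | deconjugated ketone (C11=C12, C14 ketone) | COC(=O)/C(C)=C(\C(OC)OC)C[C@H]2C(C)=CCC(=O)[C@]2(C)C(=O)CC(=O)OC/C(C)=C\I | intermediate
18 | C14 alcohol (14-OH cis to the C2 chain) | COC(=O)/C(C)=C(\C(OC)OC)C[C@H]2C(C)=CC[C@H](O)[C@]2(C)C(=O)CC(=O)OC/C(C)=C\I | intermediate
19 | C7 aldehyde (formyl cis to the methyl ester) | COC(=O)/C(C)=C(\C=O)C[C@H]2C(C)=CC[C@H](O)[C@]2(C)C(=O)CC(=O)OC/C(C)=C\I | intermediate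
20 | seco hydroxy ester, 12-membered β-keto lactone with C7 hydroxyl and uncyclised methyl ester (not isolated) | O=C1CC(=O)OC/C(C)=C\[C@H](O)/C(=C(/C)C(=O)OC)C[C@H]2C(C)=CC[C@H](O)[C@]12C | intermediate
21 | 12-membered allyl β-keto lactone fused to the butenolide and ring A (C3 and C4 joined through C(=O)–O; 14-OH free) | O=C1CC(=O)OC/C(C)=C\[C@@H]2OC(=O)C(C)=C2C[C@H]2C(C)=CC[C@H](O)[C@]12C | intermediate
22 | 14-hydroxy-2-oxobriara-5(Z),8(17),11-trien-19,7-olide (stereocentres as in the target) | O=C1CC/C(C)=C\[C@@H]2OC(=O)C(C)=C2C[C@H]2C(C)=CC[C@H](O)[C@]12C | intermediate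
23 | acetaldehyde | CC=O | starting material
24 | 14-acetoxy-2-hydroxybriara-5(Z),8(17),11-trien-19,7-olide (stereocentres as in the target) | O[C@H]1CC/C(C)=C\[C@@H]2OC(=O)C(C)=C2C[C@H]2C(C)=CC[C@H](OC(C)=O)[C@]12C | intermediate
25 | propanoyl chloride | CCC(=O)Cl | starting material
26 | CNP0112230.2, (1S,2S,7S,10S,14S,5Z)-14-acetoxy-2-propanoyloxybriara-5,8(17),11-trien-19,7-olide | CCC(=O)O[C@H]1CC/C(C)=C\[C@@H]2OC(=O)C(C)=C2C[C@H]2C(C)=CC[C@H](OC(C)=O)[C@]12C | target

## Step count and risks

Total: 14 steps. Longest linear sequence: 12 steps (steps 1–3 and 6–14); steps 4–5 make the side fragment 12.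

The three steps most likely to fail:

Step 6 (annulation). The α-branched enal is a slow iminium partner, its doubly allylic C9 methylene invites dienamine isomerisation, and the wrong acetyl group may close the ring, giving the C1 epimer. The fallback sets out from 8 and returns at 15, and fixes C1/C10 by dienophile geometry instead. (E)-Pent-2-enal is silylated (t-BuMe2SiOTf, Et3N) to (1E,3E)-1-(tert-butyldimethylsilyloxy)penta-1,3-diene F1. F1 undergoes an enantioselective Diels–Alder reaction with 8, catalysed by (R)-1-(2-methylphenyl)-3,3-diphenyltetrahydro-1H,3H-pyrrolo[1,2-c][1,3,2]oxazaborole activated with HNTf2, to give the endo adduct, the 6-formyl-5-silyloxy-2,6-dimethylcyclohex-3-enyl aldehyde F2. The (E)-enal geometry puts the C15 methyl cis and the formyl group trans to the C9 chain. Addition of 10 to the aldehyde at −78 °C gives the methyl carbinol F3, Bu4NF removes the silyl group to give the diol F4, and Dess–Martin periodinane oxidises both carbinols to 15 (one C11 epimer).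

Step 12 (decarboxylative ring contraction, the new step). Possible failures are attack at C6 (eight-membered ring), protonation of the enolate, or ionisation of the allylic butenolide C7–O bond. The fallback uses only known reactions, sets out from 15 and returns at 22. Alcohol 11 is converted (CBr4, PPh3) to (1Z)-3-bromo-1-iodo-2-methylprop-1-ene F5. The kinetic lithium enolate of 15 (LiN(SiMe3)2, −78 °C) is alkylated with F5 to give the C3–C4-linked alkenyl iodide ketone F6. Deconjugation as in step 8 gives the β,γ-unsaturated diketone F7, and LiBH(s-Bu)3 at −78 °C reduces the ring ketone to the C14 alcohol F8. Acetal hydrolysis as in step 10 gives the iodo aldehyde F9. A direct ten-membered Nozaki–Hiyama–Kishi cyclisation (CrCl2, NiCl2, the sulfonamide ligand of step 11) with lactonisation then gives 22.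

Step 13 (Evans–Tishchenko). The C2 ketone is neopentylic and sits in a ten-membered ring, so hydride transfer may be slow, and the samarium alkoxide could trigger a retro-aldol opening or reduce the butenolide. The fallback sets out from 22 and returns at 24. The C14 hydroxyl is acetylated (Ac2O, pyridine) to the 14-acetoxy-2-oxo compound F10. The C2 ketone is then reduced under reagent control with BH3·SMe2 and (R)-1-methyl-3,3-diphenyltetrahydro-1H,3H-pyrrolo[1,2-c][1,3,2]oxazaborole, which distinguishes the quaternary C1 side from the C3 methylene and gives (2S)-24.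

## Further compounds

F1 | step 6 | (1E,3E)-1-(tert-butyldimethylsilyloxy)penta-1,3-diene | C/C=C/C=C/O[Si](C)(C)C(C)(C)C
F2 | step 6 | Diels–Alder adduct, methyl (2Z)-4-[6-formyl-2,6-dimethyl-5-(tert-butyldimethylsilyloxy)cyclohex-3-en-1-yl]-3-(dimethoxymethyl)-2-methylbut-2-enoate (silyloxy cis to formyl; C15 cis to the C9 chain) | COC(=O)/C(C)=C(\C(OC)OC)C[C@H]2[C@H](C)C=C[C@H](O[Si](C)(C)C(C)(C)C)[C@]2(C)C=O
F3 | step 6 | methyl carbinol from F2 (1-hydroxyethyl on C1, carbinol epimers) | COC(=O)/C(C)=C(\C(OC)OC)C[C@H]2[C@H](C)C=C[C@H](O[Si](C)(C)C(C)(C)C)[C@]2(C)C(C)O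
F4 | step 6 | diol from F3 (C14 hydroxyl and 1-hydroxyethyl) | COC(=O)/C(C)=C(\C(OC)OC)C[C@H]2[C@H](C)C=C[C@H](O)[C@]2(C)C(C)O
F5 | step 12 | (1Z)-3-bromo-1-iodo-2-methylprop-1-ene | BrC/C(C)=C\I
F6 | step 12 | C3-alkylated diketone, the acetyl of 15 extended to C(=O)CH2CH2C(CH3)=CHI (Z) | COC(=O)/C(C)=C(\C(OC)OC)C[C@H]2C(C)C=CC(=O)[C@]2(C)C(=O)CC/C(C)=C\I
F7 | step 12 | deconjugated diketone (C11=C12) from F6 | COC(=O)/C(C)=C(\C(OC)OC)C[C@H]2C(C)=CCC(=O)[C@]2(C)C(=O)CC/C(C)=C\I
F8 | step 12 | C14 alcohol from F7 | COC(=O)/C(C)=C(\C(OC)OC)C[C@H]2C(C)=CC[C@H](O)[C@]2(C)C(=O)CC/C(C)=C\I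
F9 | step 12 | iodo aldehyde from F8 (C7 formyl cis to the methyl ester) | COC(=O)/C(C)=C(\C=O)C[C@H]2C(C)=CC[C@H](O)[C@]2(C)C(=O)CC/C(C)=C\I
F10 | step 13 | 14-acetoxy-2-oxobriara-5(Z),8(17),11-trien-19,7-olide | O=C1CC/C(C)=C\[C@@H]2OC(=O)C(C)=C2C[C@H]2C(C)=CC[C@H](OC(C)=O)[C@]12C
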